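(Its constants are assumed; no experiment stands behind them.)

solid substrate 13 mM; partner 2.00 equiv; protic impurity 2.60 mM; time 40 min

    partner + protic impurity → quenched reagent (k1 = 7.1 M⁻¹ s⁻¹)
    crystals ⇌ target, rate k2*(cs2 - [target]) while solid is left; crystals form when [target] > cs2 (cs2 = 0.16 mM, k2 = 6.8 s⁻¹)
    partner → side product (k3 = 0.14 s⁻¹)
    solid substrate ⇌ dissolved substrate, rate k4*(cs4 - [dissolved substrate]) while solid is left; crystals form when [dissolved substrate] > cs4 (cs4 = 9.5 mM, k4 = 0.96 s⁻¹)
    dissolved substrate + partner → target (k5 = 4.2 M⁻¹ s⁻¹)

- target is meant together with its crystals
- solid, in amounts per volume of the solution: solid substrate, crystals
- at the start none of the solid substrate is in solution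
- what has only dissolved of solid substrate counts as not reacted
- the reaction counts as stopped when no species that holds the solid substrate changes by six tenths of a point or more over the second half of the time
- run time (flask): 40 min

1. the state of affairs at 40 min: stopped, and by what, or still going (for what has run out or reacted, a solid counts together with what of it has only dissolved) (all of the solid substrate has reacted / the partner has run out first / it is still moving / forward and back rates have come level)
2. part of the solid substrate that has turned into other species by 40 min (what has only dissolved does not count)
3. amount of target at 40 min, in percent of the solid substrate charged
4. amount of target if the flask were left three thousand times as long, in percent of the solid substrate charged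

1. I start from late times: by its own decay the partner has a lifetime of 7.14 s, far shorter than the 40 min allowed, so what stands late is made in the first seconds, and I follow one partner molecule through them.

2. With [dissolved substrate] held at its solubility, coupling is pseudo-first-order at 0.0399 s⁻¹, against decay at 0.14 s⁻¹, so the molecule takes the coupling branch of this fork with a chance of 22.2 %.

3. But the flask starts with no dissolved substrate, and dissolving runs at 0.96 s⁻¹, so the molecule must also outlast that delay, with a chance of 84.2 %.

4. The product of these two is the coupling chance, the share of charged partner that ends as target, 18.7 %; times the 2.00 equiv charged, it puts the top of my bracket at 37.4 % target.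

5. For the bottom I hold the protic impurity at its charge, which adds a loss of 0.0185 s⁻¹, and the chance falls to 16.7 %, or 33.3 % target. The sag in [dissolved substrate] once the solid has gone is beyond my hand reckoning, so this bottom is not a strict one. I expect the partner to be used up, with conversion equal to yield, and both unchanged at long times.

6. The forecast says the partner has run out first, with 34 %, 34 % and 34 %, because “Nothing can form after that”; its yield lies inside my bracket .

The simulation gives the partner has run out first, with 34.7 %, 34.7 % and 34.7 %, which is a coupling chance of 17.4 %, between 16.7 % and 18.7 % . At 0.0622 min the partner goes to side product 3.8 times as fast as to target, and target already stands at 34.7 % by 2.00 min.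

In the neighbour flask with 0.800 equiv of partner, the same chances, times those equivalents, give between 13.3 % and 15.0 % target. The simulation of that flask gives 13.9 %.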